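**Plan**
Numbering (briarane): C1 and C10 are the ring-fusion carbons; ring A is C1, C10–C14 (C11=C20H2, C15 methyl on C1); the ten-membered ring is C1–C10 (C16 methylene on C5); the lactone is C7–O–C19(=O)–C17(C18)–C8.
Feature used: in the ten-membered ring, C5(=C16H2)–C6HCl–C7H(O) is a homoallylic anti-chlorohydrin, which is what a γ-chloroallyl metal leaves when it adds to a C7 aldehyde with allylic transposition.
Cuts: lactone C19–O7 first (C19 is carried as a silyl-protected alcohol), then C6–C7 (ten-membered ring), C4–C5 and C2–C3 (C2 arm), C8–C9 (C9 arm), and C1–C10 of ring A back to an epoxygeranyl acetate.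
Forward: ring A by titanocene radical cyclisation; C9 arm by aldol with a 4-methylbutyrolactone enolate (C7, C8, C17, C19); C2 arm by acetate aldol, thioester–alkenylzinc coupling and syn reduction; ring closure with CrCl2 from the C6 gem-dichloride; lactone last.
Stereochemistry: C14/C1/C10 from a Sharpless epoxide and the chair cyclisation (C14 inverted via the ketone); C17 from (R)-4-methylbutyrolactone, relayed to C8 and C9; C2 from a thiazolidinethione auxiliary; C4 by 1,3-syn reduction; C6 and C7 in the ring closure.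

Key step: step 26

Remark: (R)-4-methyldihydrofuran-2(3H)-one, D-(−)-diethyl tartrate and (R)-3-acetyl-4-benzyl-1,3-thiazolidine-2-thione are taken as catalogue chemicals; C19 is kept at the alcohol level until after ring closure because the lactone that builds C8–C9 is opened with hydride.

Step 1
Reactants: 1 geranyl acetate
Product: 2 (2E,6E)-8-hydroxygeranyl acetate
Conditions: SeO2 (cat.), t-BuOOH, salicylic acid (cat.), CH2Cl2, rt
Reagents that add atoms: tert-butyl hydroperoxide, CC(C)(C)OO
Why: Selenium dioxide allylic oxidation (ene reaction, then [2,3]-sigmatropic shift) should hydroxylate the E-methyl group of the electron-rich terminal alkene and leave the acetate-deactivated C2=C3 alkene alone, with no stereocentre formed.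

Step 2
Reactants: 2 (2E,6E)-8-hydroxygeranyl acetate
Product: 3 (6R,7R)-6,7-epoxy-8-hydroxygeranyl acetate
Conditions: Ti(OiPr)4 (cat.), D-(−)-diethyl tartrate (cat.), t-BuOOH, 4 Å molecular sieves, CH2Cl2, −20 °C
Reagents that add atoms: tert-butyl hydroperoxide, CC(C)(C)OO
Why: Sharpless asymmetric epoxidation acts only on the allylic alcohol alkene, and the D-(−)-tartrate complex should deliver oxygen to the face that gives the 6R,7R epoxide, whose C6–O bond becomes C14–O.

Step 3
Reactants: 3 (6R,7R)-6,7-epoxy-8-hydroxygeranyl acetate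
Product: 4 (6R,7R)-8-(tert-butyldimethylsilyloxy)-6,7-epoxygeranyl acetate
Conditions: TBSCl, imidazole, DMF, 0 °C → rt
Reagents that add atoms: tert-butyldimethylsilyl chloride, CC(C)(C)[Si](C)(C)Cl
Why: Silylation of the primary alcohol gives a radical- and base-stable ether that keeps the future C2 oxygen distinct from the C9 acetate and makes the C2 branch the larger substituent on the epoxide carbon.

Step 4
Reactants: 4 (6R,7R)-8-(tert-butyldimethylsilyloxy)-6,7-epoxygeranyl acetate
Product: 5 ring A alcohol (C14–OH equatorial and cis to C15; C1 with axial CH3 and equatorial CH2OTBS; C10 with equatorial CH2OAc; C11=C20H2)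
Conditions: Cp2TiCl2, Mn dust, THF, rt; aq. HCl work-up
Reagents that add atoms: none
Why: Titanocene-mediated radical epoxypolyene cyclisation, in which Cp2TiCl (trivalent titanium, formed in the flask) opens the epoxide to the tertiary radical, this closes 6-endo-trig onto the trisubstituted alkene and titanium capture with β-hydride elimination gives the C11=C20 methylene; C14 keeps the epoxide configuration, and the chair transition state with the titanoxy, silyloxymethyl and acetoxymethyl groups equatorial should set C1 (C15 axial) and C10.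

Step 5
Reactants: 5 ring A alcohol
Product: 6 ring A C14 ketone
Conditions: Dess–Martin periodinane, NaHCO3, CH2Cl2, rt
Reagents that add atoms: none
Why: Dess–Martin oxidation of the equatorial C14 alcohol to the ketone opens the way to the axial epimer that the target needs, with acetate, silyl ether and the quaternary C1 unaffected.

Step 6
Reactants: 6 ring A C14 ketone
Product: 8 ring A 9,14-diol (C14–OH axial and trans to C15), via hydroxy acetate 7 (not isolated)
Conditions: LiBH(s-Bu)3, THF, −78 °C; then aq. NaOH, H2O2, MeOH, 0 °C → rt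
Reagents that add atoms: none
Why: Ketone reduction by a bulky borohydride, which attacks from the equatorial direction as with 4,4-disubstituted 3-oxo terpenoids and should give the axial C14 alcohol, while the alkaline oxidative work-up that destroys the borane also saponifies the primary acetate.

Step 7
Reactants: 8 ring A 9,14-diol
Product: 9 ring A C9 aldehyde (14-OH free)
Conditions: 2,2,6,6-tetramethylpiperidin-1-oxyl (TEMPO, cat.), PhI(OAc)2, CH2Cl2, rt
Reagents that add atoms: none
Why: Oxoammonium (TEMPO) oxidation is selective for the primary alcohol, the axial C14 alcohol lies on the opposite ring face and cannot form a lactol, and the equatorial C10 aldehyde is the thermodynamically favoured epimer.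

Step 8
Reactants: 10 (R)-4-methyldihydrofuran-2(3H)-one
Product: 12 (3R,4S)-3-hydroxy-4-methyldihydrofuran-2(3H)-one, via lithium enolate 11 (not isolated)
Conditions: LiN(SiMe3)2, THF, −78 °C; then 2-(phenylsulfonyl)-3-phenyloxaziridine, −78 °C; NH4Cl
Reagents that add atoms: 2-(phenylsulfonyl)-3-phenyloxaziridine, O=S(=O)(c1ccccc1)N1OC1c1ccccc1
Why: Enolate α-hydroxylation with an N-sulfonyloxaziridine places oxygen on the future C8, mainly anti to the C17 methyl group, although this centre is erased again in step 10 and only C17 must be configurationally pure.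

Step 9
Reactants: 12 (3R,4S)-3-hydroxy-4-methyldihydrofuran-2(3H)-one
Product: 13 (3R,4S)-3-(2-methoxypropan-2-yloxy)-4-methyldihydrofuran-2(3H)-one
Conditions: 2-methoxypropene, pyridinium p-toluenesulfonate (cat.), CH2Cl2, 0 °C
Reagents that add atoms: 2-methoxypropene, COC(C)=C
Why: Acid-catalysed addition of the alcohol to the enol ether gives a mixed ketal that survives enolate formation and hydride and later turns into the acetonide.

Step 10
Reactants: 13 (3R,4S)-3-(2-methoxypropan-2-yloxy)-4-methyldihydrofuran-2(3H)-one; 9 ring A C9 aldehyde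
Product: 15 aldol adduct (C9 carbinol on C8 of the lactone; C7 lactone carbonyl; O8 mixed ketal), via lithium enolate 14 (not isolated)
Conditions: LiN(iPr)2, THF, −78 °C (13, 2.3 equiv); then 9, −78 °C; AcOH, −78 °C
Reagents that add atoms: none
Why: Lithium enolate aldol addition (one equivalent of enolate is consumed by the free C14 hydroxyl) in which the aldehyde should add trans to the C17 methyl group of the five-membered enolate, setting C8, and the chair transition state with the alkoxy group cis to the enolate oxygen and the ring A residue equatorial should place the C8 and C9 oxygens syn along C7–C10, setting C9.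

Step 11
Reactants: 15 aldol adduct
Product: 16 C7,C19-diol with O8 mixed ketal (9-OH and 14-OH free)
Conditions: LiAlH4, THF, 0 °C; aq. NaOH work-up
Reagents that add atoms: none
Why: Hydride reduction of the lactone to the diol, which the mixed ketal and the silyl ether tolerate together with the basic work-up and which touches no stereocentre.

Step 12
Reactants: 16 C7,C19-diol with O8 mixed ketal
Product: 17 7,8-acetonide 9,14,19-triol
Conditions: pyridinium p-toluenesulfonate (cat.), 4 Å molecular sieves, CH2Cl2, rt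
Reagents that add atoms: none
Why: Intramolecular transketalisation in which the oxocarbenium ion of the O8 mixed ketal is trapped by the neighbouring primary C7 hydroxyl to the terminal five-membered acetonide, the least strained of the possible ketals, which masks C7–OH and C8–OH and leaves C19–OH as the only primary alcohol.

Step 13
Reactants: 17 7,8-acetonide 9,14,19-triol
Product: 19 9,14-diacetate 19-silyl ether, via silyl ether diol 18 (not isolated)
Conditions: TBDPSCl, imidazole, CH2Cl2, 0 °C → rt; then Ac2O, Et3N, 4-(dimethylamino)pyridine (cat.), rt → 40 °C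
Reagents that add atoms: tert-butyldiphenylsilyl chloride, CC(C)(C)[Si](Cl)(c1ccccc1)c1ccccc1; acetic anhydride, CC(=O)OC(C)=O
Why: Silylation selective for the only primary alcohol, followed in the same flask by acylation of the two hindered secondary alcohols, installs the C9 and C14 acetates of the target and blocks the C9 hydroxyl that would otherwise form a lactol with the C2 aldehyde.

Step 14
Reactants: 19 9,14-diacetate 19-silyl ether
Product: 20 C2 primary alcohol
Conditions: HF·pyridine, pyridine, THF, 0 °C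
Reagents that add atoms: none
Why: Fluoride-mediated desilylation removes the primary tert-butyldimethylsilyl ether much faster than the tert-butyldiphenylsilyl ether, and the buffered medium spares the acetonide and the acetates.

Step 15
Reactants: 20 C2 primary alcohol
Product: 21 C2 aldehyde
Conditions: Dess–Martin periodinane, NaHCO3, CH2Cl2, rt
Reagents that add atoms: none
Why: Dess–Martin oxidation gives the α-quaternary, non-enolisable aldehyde under neutral conditions that leave every protecting group in place.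

Step 16
Reactants: 21 C2 aldehyde
Product: 22 (2S)-aldol adduct (N-acylthiazolidinethione)
Conditions: (R)-3-acetyl-4-benzyl-1,3-thiazolidine-2-thione, TiCl4, iPr2NEt, CH2Cl2, −78 °C; then 21, −78 °C
Reagents that add atoms: (R)-3-acetyl-4-benzyl-1,3-thiazolidine-2-thione, CC(=O)N1[C@H](Cc2ccccc2)CSC1=S
Why: Auxiliary-controlled acetate aldol addition of a chlorotitanium enolate, in whose chelated chair transition state the aldehyde approaches anti to the benzyl group, so that the R auxiliary is expected to give the 2S carbinol and to dominate over the bias of the quaternary C1.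

Step 17
Reactants: 22 (2S)-aldol adduct
Product: 23 S-ethyl thioester
Conditions: EtSH, imidazole, CH2Cl2, rt
Reagents that add atoms: ethanethiol, CCS
Why: Acyl transfer from the activated N-acylthiazolidinethione to the thiol gives the thioester and releases the auxiliary under conditions too mild to move the acetates or reverse the aldol.

Step 18
Reactants: 23 S-ethyl thioester
Product: 24 β-hydroxy enone (C4 ketone, C5=C16H2, C6–OTBS)
Conditions: (2-bromoallyloxy)(tert-butyl)dimethylsilane, t-BuLi, Et2O, −78 °C; ZnCl2; then 23, PdCl2(PPh3)2 (cat.), THF/toluene, rt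
Reagents that add atoms: (2-bromoallyloxy)(tert-butyl)dimethylsilane, C=C(Br)CO[Si](C)(C)C(C)(C)C
Why: Fukuyama coupling, in which zerovalent palladium inserts into the C–S bond, the alkenylzinc transmetalates and reductive elimination gives the ketone bearing the C5=C16 methylene and the protected C6 alcohol, while acetates, the free hydroxyl and silyl ethers are tolerated and no stereocentre is formed.

Step 19
Reactants: 24 β-hydroxy enone
Product: 25 2,4-syn-diol
Conditions: Et2BOMe, NaBH4, THF/MeOH (4:1), −78 °C; AcOH, then MeOH co-evaporation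
Reagents that add atoms: none
Why: Narasaka–Prasad reduction, in which hydride adds in 1,2-fashion to the boron chelate of the β-hydroxy enone from the face that gives the 2,4-syn diol, so that C4 is set from C2.

Step 20
Reactants: 25 2,4-syn-diol
Product: 26 2,4,9,14-tetraacetate (C6–OTBS, 7,8-acetonide, 19-OTBDPS)
Conditions: Ac2O, 4-(dimethylamino)pyridine (cat.), pyridine, rt → 40 °C
Reagents that add atoms: acetic anhydride, CC(=O)OC(C)=O
Why: Nucleophile-catalysed acetylation of both secondary alcohols completes the tetraacetate pattern, the tertiary C8 oxygen being tied up in the acetonide.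

Step 21
Reactants: 26 2,4,9,14-tetraacetate
Product: 27 C6 allylic alcohol
Conditions: HF·pyridine, pyridine, THF, 0 °C
Reagents that add atoms: none
Why: Fluoride-mediated cleavage of the primary allylic tert-butyldimethylsilyl ether is again faster than that of the tert-butyldiphenylsilyl ether and needs no acid strong enough to open the acetonide.

Step 22
Reactants: 27 C6 allylic alcohol
Product: 28 C6 enal
Conditions: MnO2, CH2Cl2, rt
Reagents that add atoms: none
Why: MnO2 oxidation is specific for the allylic alcohol and gives the 2-substituted acrolein without base, which the allylic C4 acetate would not tolerate.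

Step 23
Reactants: 28 C6 enal
Product: 29 C6 gem-dichloride (7,8-acetonide)
Conditions: (COCl)2, Ph3PO (cat.), CH2Cl2, rt
Reagents that add atoms: oxalyl chloride, O=C(Cl)C(=O)Cl
Why: Phosphine oxide-catalysed deoxydichlorination of an aldehyde (the chlorophosphonium salt takes the aldehyde oxygen and delivers two chlorides) converts the non-enolisable enal into the allylic gem-dichloride, and a 1,3-shift of chloride would be harmless because both allylic isomers give the same allylchromium species.

Step 24
Reactants: 29 C6 gem-dichloride (7,8-acetonide)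
Product: 30 gem-dichloride 7,8-diol
Conditions: CF3CO2H/H2O (9:1), CH2Cl2, 0 °C
Reagents that add atoms: none
Why: Acid hydrolysis of the terminal acetonide, kept short and cold so that the acetates, the silyl ether and the allylic dichloride survive.

Step 25
Reactants: 30 gem-dichloride 7,8-diol
Product: 31 seco aldehyde (C6 gem-dichloride, C7 aldehyde, 8-OH, tetraacetate, 19-OTBDPS)
Conditions: Dess–Martin periodinane, NaHCO3, CH2Cl2, 0 °C → rt
Reagents that add atoms: none
Why: Dess–Martin oxidation of the primary alcohol of the 1,2-diol gives the tertiary α-hydroxy aldehyde, which cannot enolise, and leaves the tertiary alcohol alone.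

Step 26
Reactants: 31 seco aldehyde
Product: 33 ten-membered 6-chloro-7,8-diol (tetraacetate, 19-OTBDPS), via γ-chloroallylchromium dichloride 32 (not isolated)
Conditions: CrCl2 (4 equiv), THF, rt, slow addition of 31 (final 2 mM); aqueous work-up
Reagents that add atoms: none
Why: Proposed new method: two equivalents of CrCl2 (divalent chromium) reduce one allylic C–Cl bond to an α-chloroallylchromium (trivalent chromium) that equilibrates to the primary C16–Cr isomer 32 with chlorine E on C6, and this adds through C6 to the C7 aldehyde with allylic transposition, forming C6–C7 and restoring the C5=C16 methylene. The closest known reactions are the intermolecular chromium-mediated γ-chloroallylation of aldehydes with 3,3- or 1,3-dichloropropenes, which gives anti chlorohydrins, and Nozaki–Hiyama allylation macrocyclisations of allylic halide aldehydes; their combination in one ring closure is new. The ten-membered ring (C1–C10) closes in a 10-exo-trig carbonyl addition, favoured over oligomerisation by slow addition at high dilution and by the turn that ring A and the quaternary C1 and C8 impose on the chain. C6 is set by the six-membered chair transition state of the E-chloroallylchromium, which places chlorine and the new C7 oxygen anti; C7 is set by C8, because the chromium alkoxide of the free C8 hydroxyl can chelate the aldehyde so that the tethered nucleophile arrives on the chelate face that carries C9. The step needs γ-selective attack (given by the cyclic transition state), reduction of one C–Cl bond only (the gem-dichloride is reduced much faster than the secondary allylic chloride of the product, and the reagent is kept to a small excess), and tolerance of four acetates, a silyl ether and a free tertiary alcohol, which organochromium reagents show.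

Step 27
Reactants: 33 ten-membered 6-chloro-7,8-diol
Product: 34 7,8,19-triol
Conditions: HF·pyridine, pyridine, THF, rt
Reagents that add atoms: none
Why: Fluoride-mediated cleavage of the tert-butyldiphenylsilyl ether frees the primary C19 alcohol, while the acetates, the allylic chloride and the diol are stable to buffered HF.

Step 28
Reactants: 34 7,8,19-triol
Product: 37 CNP0186618.1, via C19 aldehyde 35 (not isolated), via lactol 36 (not isolated)
Conditions: 2,2,6,6-tetramethylpiperidin-1-oxyl (TEMPO, cat.), PhI(OAc)2, CH2Cl2, rt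
Reagents that add atoms: none
Why: Oxidative lactonisation of a 1,4-diol, in which TEMPO oxidation of the primary C19 alcohol, lactol formation with the C7 hydroxyl and a second oxidation close the γ-lactone, while the tertiary C8 alcohol and the acetates are inert and C17 should not epimerise under these near-neutral conditions.

**Compound list**
1 | geranyl acetate | CC(=O)OC/C=C(\C)CCC=C(C)C | starting material
2 | (2E,6E)-8-hydroxygeranyl acetate | CC(=O)OC/C=C(\C)CC/C=C(\C)CO | intermediate
3 | (6R,7R)-6,7-epoxy-8-hydroxygeranyl acetate | CC(=O)OC/C=C(\C)CC[C@H]1O[C@]1(C)CO | intermediate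
4 | (6R,7R)-8-(tert-butyldimethylsilyloxy)-6,7-epoxygeranyl acetate | CC(=O)OC/C=C(\C)CC[C@H]1O[C@]1(C)CO[Si](C)(C)C(C)(C)C | intermediate
5 | ring A alcohol; C14–OH equatorial (C14 epimer of the target series), C1 and C10 as in 37 | C=C1CC[C@@H](O)[C@](C)(CO[Si](C)(C)C(C)(C)C)[C@H]1COC(C)=O | intermediate
6 | ring A C14 ketone | C=C1CCC(=O)[C@](C)(CO[Si](C)(C)C(C)(C)C)[C@H]1COC(C)=O | intermediate
7 | axial C14 alcohol, 9-acetate | C=C1CC[C@H](O)[C@](C)(CO[Si](C)(C)C(C)(C)C)[C@H]1COC(C)=O | intermediate (not isolated)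
8 | ring A 9,14-diol, C14–OH axial | C=C1CC[C@H](O)[C@](C)(CO[Si](C)(C)C(C)(C)C)[C@H]1CO | intermediate
9 | ring A C9 aldehyde, 14-OH free | C=C1CC[C@H](O)[C@](C)(CO[Si](C)(C)C(C)(C)C)[C@H]1C=O | intermediate
10 | (R)-4-methyldihydrofuran-2(3H)-one | O=C1C[C@@H](C)CO1 | starting material
11 | lithium enolate of 10 | [Li]OC1=C[C@@H](C)CO1 | intermediate (not isolated)
12 | (3R,4S)-3-hydroxy-4-methyldihydrofuran-2(3H)-one | O=C1[C@H](O)[C@@H](C)CO1 | intermediate
13 | (3R,4S)-3-(2-methoxypropan-2-yloxy)-4-methyldihydrofuran-2(3H)-one | O=C1[C@H](OC(C)(C)OC)[C@@H](C)CO1 | intermediate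
14 | lithium enolate of 13 | [Li]OC1=C(OC(C)(C)OC)[C@@H](C)CO1 | intermediate (not isolated)
15 | aldol adduct; lactone C7(=O)–O–C19, O8 mixed ketal, 9-OH, 14-OH, C2–OTBS | C=C1CC[C@H](O)[C@](C)(CO[Si](C)(C)C(C)(C)C)[C@H]1[C@H](O)[C@]2(OC(C)(C)OC)[C@@H](C)COC2=O | intermediate
16 | C7,C19-diol with O8 mixed ketal | C=C1CC[C@H](O)[C@](C)(CO[Si](C)(C)C(C)(C)C)[C@H]1[C@H](O)[C@](OC(C)(C)OC)([C@@H](C)CO)CO | intermediate
17 | 7,8-acetonide 9,14,19-triol | C=C1CC[C@H](O)[C@](C)(CO[Si](C)(C)C(C)(C)C)[C@H]1[C@H](O)[C@]2(OC(C)(C)OC2)[C@@H](C)CO | intermediate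
18 | 19-O-TBDPS ether of 17 | C=C1CC[C@H](O)[C@](C)(CO[Si](C)(C)C(C)(C)C)[C@H]1[C@H](O)[C@]2(OC(C)(C)OC2)[C@@H](C)CO[Si](c3ccccc3)(c4ccccc4)C(C)(C)C | intermediate (not isolated)
19 | 9,14-diacetate of 18 | C=C1CC[C@H](OC(C)=O)[C@](C)(CO[Si](C)(C)C(C)(C)C)[C@H]1[C@H](OC(C)=O)[C@]2(OC(C)(C)OC2)[C@@H](C)CO[Si](c3ccccc3)(c4ccccc4)C(C)(C)C | intermediate
20 | C2 primary alcohol | C=C1CC[C@H](OC(C)=O)[C@](C)(CO)[C@H]1[C@H](OC(C)=O)[C@]2(OC(C)(C)OC2)[C@@H](C)CO[Si](c3ccccc3)(c4ccccc4)C(C)(C)C | intermediate
21 | C2 aldehyde | C=C1CC[C@H](OC(C)=O)[C@](C)(C=O)[C@H]1[C@H](OC(C)=O)[C@]2(OC(C)(C)OC2)[C@@H](C)CO[Si](c3ccccc3)(c4ccccc4)C(C)(C)C | intermediate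
22 | (2S)-aldol adduct, N-acylthiazolidinethione | C=C1CC[C@H](OC(C)=O)[C@](C)([C@@H](O)CC(=O)N5[C@H](Cc6ccccc6)CSC5=S)[C@H]1[C@H](OC(C)=O)[C@]2(OC(C)(C)OC2)[C@@H](C)CO[Si](c3ccccc3)(c4ccccc4)C(C)(C)C | intermediate
23 | S-ethyl thioester | C=C1CC[C@H](OC(C)=O)[C@](C)([C@@H](O)CC(=O)SCC)[C@H]1[C@H](OC(C)=O)[C@]2(OC(C)(C)OC2)[C@@H](C)CO[Si](c3ccccc3)(c4ccccc4)C(C)(C)C | intermediate
24 | β-hydroxy enone | C=C1CC[C@H](OC(C)=O)[C@](C)([C@@H](O)CC(=O)C(=C)CO[Si](C)(C)C(C)(C)C)[C@H]1[C@H](OC(C)=O)[C@]2(OC(C)(C)OC2)[C@@H](C)CO[Si](c3ccccc3)(c4ccccc4)C(C)(C)C | intermediate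
25 | 2,4-syn-diol | C=C1CC[C@H](OC(C)=O)[C@](C)([C@@H](O)C[C@@H](O)C(=C)CO[Si](C)(C)C(C)(C)C)[C@H]1[C@H](OC(C)=O)[C@]2(OC(C)(C)OC2)[C@@H](C)CO[Si](c3ccccc3)(c4ccccc4)C(C)(C)C | intermediate
26 | 2,4,9,14-tetraacetate | C=C1CC[C@H](OC(C)=O)[C@](C)([C@@H](OC(C)=O)C[C@@H](OC(C)=O)C(=C)CO[Si](C)(C)C(C)(C)C)[C@H]1[C@H](OC(C)=O)[C@]2(OC(C)(C)OC2)[C@@H](C)CO[Si](c3ccccc3)(c4ccccc4)C(C)(C)C | intermediate
27 | C6 allylic alcohol | C=C1CC[C@H](OC(C)=O)[C@](C)([C@@H](OC(C)=O)C[C@@H](OC(C)=O)C(=C)CO)[C@H]1[C@H](OC(C)=O)[C@]2(OC(C)(C)OC2)[C@@H](C)CO[Si](c3ccccc3)(c4ccccc4)C(C)(C)C | intermediate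
28 | C6 enal | C=C1CC[C@H](OC(C)=O)[C@](C)([C@@H](OC(C)=O)C[C@@H](OC(C)=O)C(=C)C=O)[C@H]1[C@H](OC(C)=O)[C@]2(OC(C)(C)OC2)[C@@H](C)CO[Si](c3ccccc3)(c4ccccc4)C(C)(C)C | intermediate
29 | C6 gem-dichloride, 7,8-acetonide | C=C1CC[C@H](OC(C)=O)[C@](C)([C@@H](OC(C)=O)C[C@@H](OC(C)=O)C(=C)C(Cl)Cl)[C@H]1[C@H](OC(C)=O)[C@]2(OC(C)(C)OC2)[C@@H](C)CO[Si](c3ccccc3)(c4ccccc4)C(C)(C)C | intermediate
30 | gem-dichloride 7,8-diol | C=C1CC[C@H](OC(C)=O)[C@](C)([C@@H](OC(C)=O)C[C@@H](OC(C)=O)C(=C)C(Cl)Cl)[C@H]1[C@H](OC(C)=O)[C@](O)([C@@H](C)CO[Si](c2ccccc2)(c3ccccc3)C(C)(C)C)CO | intermediate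
31 | seco aldehyde (ring-closure precursor) | C=C1CC[C@H](OC(C)=O)[C@](C)([C@@H](OC(C)=O)C[C@@H](OC(C)=O)C(=C)C(Cl)Cl)[C@H]1[C@H](OC(C)=O)[C@](O)([C@@H](C)CO[Si](c2ccccc2)(c3ccccc3)C(C)(C)C)C=O | intermediate
32 | γ-chloroallylchromium dichloride (Cr on C16, C5=C6 E) | C=C1CC[C@H](OC(C)=O)[C@](C)([C@@H](OC(C)=O)C[C@@H](OC(C)=O)/C(C[Cr](Cl)Cl)=C\Cl)[C@H]1[C@H](OC(C)=O)[C@](O)([C@@H](C)CO[Si](c2ccccc2)(c3ccccc3)C(C)(C)C)C=O | intermediate (not isolated)
33 | ten-membered 6-chloro-7,8-diol, tetraacetate, 19-OTBDPS (ring-closure product) | C=C1CC[C@H](OC(C)=O)[C@]2(C)[C@@H](OC(C)=O)C[C@@H](OC(C)=O)C(=C)[C@H](Cl)[C@H](O)[C@@](O)([C@@H](C)CO[Si](c3ccccc3)(c4ccccc4)C(C)(C)C)[C@@H](OC(C)=O)[C@@H]12 | intermediate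
34 | 7,8,19-triol | C=C1CC[C@H](OC(C)=O)[C@]2(C)[C@@H](OC(C)=O)C[C@@H](OC(C)=O)C(=C)[C@H](Cl)[C@H](O)[C@@](O)([C@@H](C)CO)[C@@H](OC(C)=O)[C@@H]12 | intermediate
35 | C19 aldehyde | C=C1CC[C@H](OC(C)=O)[C@]2(C)[C@@H](OC(C)=O)C[C@@H](OC(C)=O)C(=C)[C@H](Cl)[C@H](O)[C@@](O)([C@@H](C)C=O)[C@@H](OC(C)=O)[C@@H]12 | intermediate (not isolated)
36 | lactol (C19 epimers) | C=C1CC[C@H](OC(C)=O)[C@]2(C)[C@@H](OC(C)=O)C[C@@H](OC(C)=O)C(=C)[C@H](Cl)[C@@H]3OC(O)[C@H](C)[C@@]3(O)[C@@H](OC(C)=O)[C@@H]12 | intermediate (not isolated)
37 | CNP0186618.1 (1R,2S,4R,6S,7R,8R,9S,10S,14S,17R) | C=C1CC[C@H](OC(C)=O)[C@]2(C)[C@@H](OC(C)=O)C[C@@H](OC(C)=O)C(=C)[C@H](Cl)[C@@H]3OC(=O)[C@H](C)[C@@]3(O)[C@@H](OC(C)=O)[C@@H]12 | target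

**Step count and risks**
Total: 28 steps. Longest linear sequence: 26 steps (steps 1–7 and 10–28, from geranyl acetate).

Step 26 (ring closure, proposed new method). It may fail through oligomerisation instead of ring closure. It may also fail through a second reduction of the secondary allylic chloride, followed by loss of the C7 oxygen to a diene. Attack on the wrong face of the C7 aldehyde is a further risk. Fallback with known chemistry, setting out from 27: Appel bromination (CBr4, PPh3) should give the allylic bromide F1. Acetonide hydrolysis as in step 24 gives the bromo diol F2, and Dess–Martin oxidation gives the bromo aldehyde F3. The established intramolecular Nozaki–Hiyama allylation (CrCl2, THF, high dilution) then closes the ten-membered ring to the chlorine-free homoallylic alcohol F4. Oxidation gives the C7 ketone F5. Enolisation toward C6 (C8 is quaternary), silylation and N-chlorosuccinimide give the 6-chloro ketone F6. Hydride reduction anti to the C–Cl bond (NaBH4, CeCl3) comes back to 33.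

Step 4 (radical cyclisation). The tertiary radical may lose the β-silyloxy group before it cyclises, or the chair may discriminate poorly between the methyl and silyloxymethyl groups at C1. Fallback, setting out from 1: Shi epoxidation (fructose-derived ketone, KHSO5) of the terminal alkene gives (R)-6,7-epoxygeranyl acetate F7. The same titanocene cyclisation, now of a radical with two methyl groups so that no C1 selectivity is needed, gives the gem-dimethyl cyclohexanol F8. Hydroxyl-directed C–H oxidation of the equatorial methyl group follows: the diethylhydrosilyl ether F9 (Et2SiH2, [Ir(cod)OMe]2 cat.) undergoes iridium-catalysed γ-C–H silylation to the oxasilolane F10, and Tamao–Fleming oxidation gives the 1,3-diol F11. Silylation of the primary alcohol (TBSCl, imidazole) comes back to 5.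

Step 23 (deoxydichlorination). The chlorophosphonium medium may open the acetonide, or chloride may displace the allylic C4 acetate of the enal in an SN2′ process. Fallback, setting out from 28: condensation with 1,2-bis(tert-butyldimethylsilyl)hydrazine (Sc(OTf)3 cat.) gives the N-silyl hydrazone F12. Oxidative chlorination with CuCl2 and Et3N then converts it into the gem-dichloride under base-buffered conditions and comes back to 29.

**Further compounds**
F1 | step 26 | allylic bromide (7,8-acetonide) | C=C1CC[C@H](OC(C)=O)[C@](C)([C@@H](OC(C)=O)C[C@@H](OC(C)=O)C(=C)CBr)[C@H]1[C@H](OC(C)=O)[C@]2(OC(C)(C)OC2)[C@@H](C)CO[Si](c3ccccc3)(c4ccccc4)C(C)(C)C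
F2 | step 26 | bromo diol | C=C1CC[C@H](OC(C)=O)[C@](C)([C@@H](OC(C)=O)C[C@@H](OC(C)=O)C(=C)CBr)[C@H]1[C@H](OC(C)=O)[C@](O)([C@@H](C)CO[Si](c2ccccc2)(c3ccccc3)C(C)(C)C)CO
F3 | step 26 | bromo aldehyde | C=C1CC[C@H](OC(C)=O)[C@](C)([C@@H](OC(C)=O)C[C@@H](OC(C)=O)C(=C)CBr)[C@H]1[C@H](OC(C)=O)[C@](O)([C@@H](C)CO[Si](c2ccccc2)(c3ccccc3)C(C)(C)C)C=O
F4 | step 26 | chlorine-free ten-membered homoallylic alcohol (C7 epimers) | C=C1CC[C@H](OC(C)=O)[C@]2(C)[C@@H](OC(C)=O)C[C@@H](OC(C)=O)C(=C)CC(O)[C@@](O)([C@@H](C)CO[Si](c3ccccc3)(c4ccccc4)C(C)(C)C)[C@@H](OC(C)=O)[C@@H]12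
F5 | step 26 | C7 ketone | C=C1CC[C@H](OC(C)=O)[C@]2(C)[C@@H](OC(C)=O)C[C@@H](OC(C)=O)C(=C)CC(=O)[C@@](O)([C@@H](C)CO[Si](c3ccccc3)(c4ccccc4)C(C)(C)C)[C@@H](OC(C)=O)[C@@H]12
F6 | step 26 | 6-chloro C7 ketone | C=C1CC[C@H](OC(C)=O)[C@]2(C)[C@@H](OC(C)=O)C[C@@H](OC(C)=O)C(=C)[C@H](Cl)C(=O)[C@@](O)([C@@H](C)CO[Si](c3ccccc3)(c4ccccc4)C(C)(C)C)[C@@H](OC(C)=O)[C@@H]12
F7 | step 4 | (R)-6,7-epoxygeranyl acetate | CC(=O)OC/C=C(\C)CC[C@H]1OC1(C)C
F8 | step 4 | gem-dimethyl ring A alcohol | C=C1CC[C@@H](O)C(C)(C)[C@H]1COC(C)=O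
F9 | step 4 | diethylhydrosilyl ether of F8 | C=C1CC[C@@H](O[SiH](CC)CC)C(C)(C)[C@H]1COC(C)=O
F10 | step 4 | oxasilolane | C=C1CC[C@H]2O[Si](CC)(CC)C[C@]2(C)[C@H]1COC(C)=O
F11 | step 4 | ring A 2,14-diol 9-acetate | C=C1CC[C@@H](O)[C@](C)(CO)[C@H]1COC(C)=O
F12 | step 23 | N-(tert-butyldimethylsilyl)hydrazone of 28 | C=C1CC[C@H](OC(C)=O)[C@](C)([C@@H](OC(C)=O)C[C@@H](OC(C)=O)C(=C)C=NN[Si](C)(C)C(C)(C)C)[C@H]1[C@H](OC(C)=O)[C@]2(OC(C)(C)OC2)[C@@H](C)CO[Si](c3ccccc3)(c4ccccc4)C(C)(C)C
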